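**Retrosynthetic overview**
1. Late operations: free C15-OH, acylate C8-OH with (Z)-4-acetoxy-2-methylbut-2-enoic acid, and methylenate C11 of a protected 1β,10α-epoxy-13-norgermacradien-6α,12-olide.
2. Key disconnection: C1–C10. This is the C–C bond of the oxirane (ring C) and also a bond of the ten-membered carbocycle (ring A). An intramolecular sulfonium-ylide epoxidation (C1 tetrahydrothiophenium salt plus C10 methyl ketone) closes rings A and C together from a monocyclic butyrolactone.
3. Enabling feature: C1 is both an oxirane carbon and the allylic terminus of the C2=C3–C4=C5 diene, so a C1 sulfonium salt is far more acidic than the ketone. C10 is the oxirane carbon that bears the C14 methyl group, i.e. a latent methyl ketone. The two ring-cis double bonds and the trans-fused lactone ring B (O–C6–C7–C11–C12) fold C1 towards C10.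
4. The seco precursor comes from a Stille coupling (C3–C4), an L-proline aldol with acetone (C8–C9, sets C8) and a thiazolidinethione syn-aldol/lactonisation (C6–C7, sets C6 and C7). The building blocks are butynediol, a succinate, acetone and propargyl alcohol.
5. Ring order: lactone B first (step 5), then carbocycle A and oxirane C together (step 13). C13 is added afterwards because the ylide would cyclopropanate an α-methylene lactone.

Key step: step 13

Remark: germacrane numbering (C1–C15) and the α/β descriptors of the target are used for all intermediates. C4=C5 is cis in the ring (C3 cis to C6) but is E by CIP once C15 carries oxygen, and the C8 ester side chain is taken as drawn, (Z), i.e. the 4-acetoxyangelate type.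

**Step 1**
Reactants: 1 but-2-yne-1,4-diol
Product: 2 4-(tert-butyldiphenylsilyloxy)but-2-yn-1-ol
Conditions: NaH (1.0 equiv), THF, 0 °C to rt; then t-BuPh2SiCl (1.0 equiv)
Reagents that add atoms: tert-butyldiphenylsilyl chloride, CC(C)(C)[Si](Cl)(c1ccccc1)c1ccccc1
Why: O-silylation of the sparingly soluble monosodium alkoxide of a symmetrical diol should stop at the monoether, and no stereocenter is involved.

**Step 2**
Reactants: 2 4-(tert-butyldiphenylsilyloxy)but-2-yn-1-ol
Product: 4 (Z)-4-(tert-butyldiphenylsilyloxy)-3-iodobut-2-en-1-ol, via alkenylaluminate 3 (not isolated)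
Conditions: NaAlH2(OCH2CH2OMe)2, THF, 0 °C to rt; then I2, THF, −78 °C to 0 °C
Reagents that add atoms: iodine, II
Why: Hydroxyl-directed trans-hydroalumination of a propargylic alcohol puts aluminium on the distal alkyne carbon (C4) cis to C6 in a five-membered aluminate, and iodinolysis with retention fixes the C4=C5 geometry (iodine, the later C3, cis to C6).

**Step 3**
Reactants: 4 (Z)-4-(tert-butyldiphenylsilyloxy)-3-iodobut-2-en-1-ol
Product: 5 (Z)-4-(tert-butyldiphenylsilyloxy)-3-iodobut-2-enal
Conditions: MnO2 (excess), CH2Cl2, rt, dark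
Reagents that add atoms: none
Why: Allylic alcohol oxidation with MnO2 is neutral and heterogeneous, so the (Z)-β-iodoenal should form without geometric isomerisation.

**Step 4**
Reactants: 6 (S)-4-benzyl-1,3-thiazolidine-2-thione; 7 methyl 4-chloro-4-oxobutanoate
Product: 8 methyl 4-[(4S)-4-benzyl-2-thioxo-1,3-thiazolidin-3-yl]-4-oxobutanoate
Conditions: Et3N, DMAP (cat.), CH2Cl2, 0 °C to rt
Reagents that add atoms: none
Why: N-acylation of the thiazolidinethione with an acid chloride gives the thermodynamically preferred N-acyl compound and leaves the auxiliary stereocenter untouched.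

**Step 5**
Reactants: 8 methyl 4-[(4S)-4-benzyl-2-thioxo-1,3-thiazolidin-3-yl]-4-oxobutanoate; 5 (Z)-4-(tert-butyldiphenylsilyloxy)-3-iodobut-2-enal
Product: 11 trans-lactone imide (ring B; H-6β/H-7α; C7 carries the C8 acyl thiazolidinethione; C6 carries the (Z)-2-iodo-3-silyloxyprop-1-enyl group), via titanium enolate 9 (not isolated), via titanium aldolate 10 (not isolated)
Conditions: TiCl4 (1.05 equiv), i-Pr2NEt (1.1 equiv), N-methyl-2-pyrrolidinone (1.0 equiv), CH2Cl2, 0 °C; then 5, −78 °C to rt; aq. NH4Cl
Reagents that add atoms: none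
Why: In this Evans-type syn aldol reaction of the titanium (Z)-enolate of an N-acylthiazolidinethione, the non-chelated chair transition state reacts on the enolate face opposite to the benzyl group and sets C6 and C7, and the syn aldolate then lactonises onto the methyl ester to give the trans-lactone.

**Step 6**
Reactants: 11 trans-lactone imide
Product: 12 trans-lactone aldehyde (C8 formyl group on C7; H-6β/H-7α; C4 iodide)
Conditions: i-Bu2AlH (1.1 equiv), CH2Cl2, −78 °C; aq. potassium sodium tartrate
Reagents that add atoms: none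
Why: Reductive cleavage of the activated N-acylthiazolidinethione by i-Bu2AlH should be much faster than lactone reduction at −78 °C (fading of the yellow colour marks the end point) and should stop at the aldehyde without touching C6 or C7.

**Step 7**
Reactants: 12 trans-lactone aldehyde; 13 acetone
Product: 14 8β-hydroxy ketone (C8 R; C10 methyl ketone; H-6β/H-7α; C4 iodide)
Conditions: L-proline (30 mol %), acetone/DMSO 1:4, rt
Reagents that add atoms: none
Why: In this proline-catalysed direct aldol reaction (enamine catalysis) the L-proline enamine of acetone should attack the Re face of the α-branched aldehyde in the acid-organised chair transition state, which sets C8 (R, 8β-OH) under catalyst control while C7 keeps its thermodynamically preferred trans arrangement.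

**Step 8**
Reactants: 14 8β-hydroxy ketone
Product: 15 8β-triethylsilyl ether of 14
Conditions: Et3SiCl, imidazole, DMF, 0 °C
Reagents that add atoms: triethylsilyl chloride, CC[Si](Cl)(CC)CC
Why: Imidazole-mediated O-silylation protects the β-hydroxy ketone under conditions too mild for enol silane formation, dehydration or translactonisation, and no stereocenter changes.

**Step 9**
Reactants: 16 prop-2-yn-1-ol
Product: 18 (Z)-3-(tributylstannyl)prop-2-en-1-ol, via alkenylaluminate 17 (not isolated)
Conditions: LiAlH4, THF, 0 °C to rt; then Bu3SnOTf, −78 °C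
Reagents that add atoms: tributyltin trifluoromethanesulfonate, CCCC[Sn](CCCC)(CCCC)OS(=O)(=O)C(F)(F)F
Why: Hydroxyl-directed trans-hydroalumination of propargyl alcohol followed by aluminium-to-tin exchange with retention should give the (Z)-alkenylstannane, which fixes the C2=C3 geometry.

**Step 10**
Reactants: 15 8β-triethylsilyl ether; 18 (Z)-3-(tributylstannyl)prop-2-en-1-ol
Product: 19 seco dienol (C1 primary alcohol; 2Z,4E-diene with C1 cis to C4 and C3 cis to C6; 8β-OSiEt3; C10 ketone; 15-OSiPh2t-Bu)
Conditions: Pd2(dba)3 (5 mol %), AsPh3 (20 mol %), CuI (10 mol %), DMF, rt, dark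
Reagents that add atoms: none
Why: The Stille cross-coupling proceeds with retention at both sp2 carbons and so forms C3–C4 with the cis,cis-diene geometry, because zerovalent palladium inserts into the C–I bond faster than it can ionise the hindered allylic C6–O bond of the lactone.

**Step 11**
Reactants: 19 seco dienol
Product: 20 C1 allylic bromide of 19
Conditions: CBr4, PPh3, CH2Cl2, −30 °C
Reagents that add atoms: carbon tetrabromide, BrC(Br)(Br)Br
Why: In the Appel reaction bromide displaces the alkoxyphosphonium group at primary C1 by SN2 under neutral conditions, which leaves the silyl ethers, the ketone and both double-bond geometries intact.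

**Step 12**
Reactants: 20 C1 allylic bromide
Product: 21 C1 tetrahydrothiophenium tetrafluoroborate (dienylic sulfonium salt of the seco keto lactone)
Conditions: tetrahydrothiophene (3 equiv), NaBF4 (5 equiv), CH2Cl2/H2O, rt, dark
Reagents that add atoms: tetrahydrothiophene, C1CCSC1; sodium tetrafluoroborate, [Na+].F[B-](F)(F)F
Why: SN2 S-alkylation of a cyclic sulfide by a primary allylic bromide, combined with biphasic exchange to the non-nucleophilic BF4 anion, should suppress reversal and allylic scrambling.

**Step 13**
Reactants: 21 C1 tetrahydrothiophenium tetrafluoroborate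
Product: 24 1β,10α-epoxy-8β-(triethylsilyloxy)-15-(tert-butyldiphenylsilyloxy)-13-norgermacra-2Z,4E-dien-6α,12-olide (both double bonds cis in ring A; trans-oxirane; trans-lactone), via sulfonium ylide 22 (not isolated), via betaine 23 (not isolated)
Conditions: Cs2CO3 (3 equiv), MeCN, 0 °C to rt, syringe-pump addition of 21 (final concentration about 1 mM)
Reagents that add atoms: none
Why: Proposed new method: Cs2CO3 removes a C1 proton of the dienylic sulfonium salt (acidified by the sulfonium group and by the C2=C3–C4=C5 diene, far below the C9/C14 ketone and C11 lactone protons), ylide 22 adds through C1 to the C10 ketone (10-exo-trig, closes carbocycle A), and the alkoxide of betaine 23 displaces tetrahydrothiophene from C1 with inversion (3-exo-tet, closes oxirane C), so two rings and two stereocenters arise in one operation. The closest known reaction types are the intermolecular Corey–Chaykovsky epoxidation of ketones with allylic sulfonium ylides and its intramolecular version that builds five- to seven-membered rings fused to an oxirane, and what is new here is the closure of a ten-membered ring. C10 should be set by C8, because in the dipole-minimised conformer of the C8(OSiEt3)–C9–C10=O segment (1,3-anti polar model), with C8 held by the trans-lactone, the Si face of the carbonyl group lies on the path of C1, which puts the oxygen α and C14 β. C1 should be set relative to C10 in the betaine, because only the anti betaine with C2 antiperiplanar to C9 can bring the alkoxide antiperiplanar to sulfur and close, while the syn betaine should revert to ylide and ketone, so the trans (1β,10α) oxirane is expected. The step needs α- over γ-attack of the ylide (general for sulfonium allylides, since only the α-adduct has a leaving group that traps it), ring closure over oligomerisation (high dilution, a low stationary ylide concentration with a weak heterogeneous base, and the fold imposed by the two cis double bonds and lactone ring B), and the absence of a competing acceptor (the C11 methylene group, which such ylides would cyclopropanate, is therefore added only in step 14). The Z geometry of C2=C3 should survive because the charge stays largely on C1 next to sulfur and Z-allyl anions are not disfavoured against their E isomers.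

**Step 14**
Reactants: 24 13-nor epoxy lactone
Product: 28 1β,10α-epoxy-8β-(triethylsilyloxy)-15-(tert-butyldiphenylsilyloxy)germacra-2Z,4E,11(13)-trien-6α,12-olide, via lithium enolate 25 (not isolated), via Mannich base 26 (not isolated), via methiodide 27 (not isolated)
Conditions: LiN(i-Pr)2 (1.2 equiv), THF, −78 °C; CH2=NMe2 iodide, −78 °C to rt; then MeI, CH2Cl2, rt; then aq. NaHCO3
Reagents that add atoms: Eschenmoser's salt (N,N-dimethylmethyleneiminium iodide), C=[N+](C)C.[I-]
Why: Mannich-type α-aminomethylation of the lactone enolate with Eschenmoser's salt (anti to the C7 side chain), quaternisation and E1cB (Hofmann-type) elimination install the exocyclic C11=C13 bond, the transient C11 stereocenter is destroyed again, and the only proton acidic to the amide base at −78 °C is at C11.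

**Step 15**
Reactants: 28 α-methylene lactone
Product: 29 1β,10α-epoxy-8β-hydroxy-15-(tert-butyldiphenylsilyloxy)germacra-2Z,4E,11(13)-trien-6α,12-olide
Conditions: HF·pyridine, pyridine, THF, 0 °C
Reagents that add atoms: none
Why: In this selective desilylation the secondary Et3Si ether is cleaved by pyridine-buffered HF far faster than the primary t-BuPh2Si ether, and the excess pyridine should keep the dienyl oxirane intact.

**Step 16**
Reactants: 30 but-2-yn-1-ol
Product: 32 (Z)-3-iodobut-2-en-1-ol, via alkenylaluminate 31 (not isolated)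
Conditions: NaAlH2(OCH2CH2OMe)2, THF, 0 °C to rt; then I2, THF, −78 °C to 0 °C
Reagents that add atoms: iodine, II
Why: Hydroxyl-directed trans-hydroalumination and iodinolysis with retention place iodine cis to the CH2OH group, which fixes the (Z) geometry of the side chain.

**Step 17**
Reactants: 32 (Z)-3-iodobut-2-en-1-ol
Product: 33 (Z)-3-iodobut-2-en-1-yl acetate
Conditions: Ac2O, pyridine, CH2Cl2, 0 °C to rt
Reagents that add atoms: acetic anhydride, CC(=O)OC(C)=O
Why: Acetylation before the carboxyl group is introduced ensures that a free (Z)-γ-hydroxy acid, which would close to the butenolide, never appears.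

**Step 18**
Reactants: 33 (Z)-3-iodobut-2-en-1-yl acetate
Product: 34 (Z)-4-acetoxy-2-methylbut-2-enoic acid
Conditions: PdCl2(PPh3)2 (3 mol %), CO (1 atm), H2O, Et3N, THF, rt
Reagents that add atoms: carbon monoxide, [C-]#[O+]; water, O
Why: Palladium-catalysed hydroxycarbonylation of an alkenyl iodide proceeds with retention of geometry, and under CO the oxidative addition of zerovalent palladium into the C–I bond should be much faster than ionisation of the primary allylic acetate.

**Step 19**
Reactants: 34 (Z)-4-acetoxy-2-methylbut-2-enoic acid; 29 8β-alcohol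
Product: 36 8β-[(Z)-4-acetoxy-2-methylbut-2-enoyloxy]-1β,10α-epoxy-15-(tert-butyldiphenylsilyloxy)germacra-2Z,4E,11(13)-trien-6α,12-olide, via mixed anhydride 35 (not isolated)
Conditions: 34, 2,4,6-trichlorobenzoyl chloride, Et3N, toluene, rt; then 29, toluene, 60 °C (no nucleophilic catalyst)
Reagents that add atoms: none
Why: The Yamaguchi esterification through the mixed anhydride acylates the C8 oxygen with retention at C8, and leaving out a nucleophilic catalyst avoids the addition–elimination path that turns angelate-type (Z)-acyl groups into their (E) isomers.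

**Step 20**
Reactants: 36 15-O-silyl ester
Product: 37 target, (1R,6R,7R,8R,10R)-8β-[(Z)-4-acetoxy-2-methylbut-2-enoyloxy]-1β,10α-epoxy-15-hydroxygermacra-2Z,4E,11(13)-trien-6α,12-olide
Conditions: Bu4NF, AcOH (1:1), THF, 0 °C to rt
Reagents that add atoms: none
Why: Fluoride-mediated desilylation buffered with acetic acid is close to neutral, so the acetate, the α-methylene lactone, the (Z)-enoate and the dienyl oxirane should survive and no stereocenter is touched.

**Compound list**
1 | but-2-yne-1,4-diol | OCC#CCO | starting material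
2 | 4-(tert-butyldiphenylsilyloxy)but-2-yn-1-ol | OCC#CCO[Si](c1ccccc1)(c1ccccc1)C(C)(C)C | intermediate
3 | sodium cyclic alkenylaluminate from 2 (Al on C4, cis to C6) | [Na+].COCCO[Al-]1(OCCOC)OCC=C1CO[Si](c2ccccc2)(c3ccccc3)C(C)(C)C | intermediate
4 | (Z)-4-(tert-butyldiphenylsilyloxy)-3-iodobut-2-en-1-ol | OC/C=C(\I)CO[Si](c1ccccc1)(c1ccccc1)C(C)(C)C | intermediate
5 | (Z)-4-(tert-butyldiphenylsilyloxy)-3-iodobut-2-enal | O=C/C=C(\I)CO[Si](c1ccccc1)(c1ccccc1)C(C)(C)C | intermediate
6 | (S)-4-benzyl-1,3-thiazolidine-2-thione | S=C1N[C@@H](Cc2ccccc2)CS1 | starting material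
7 | methyl 4-chloro-4-oxobutanoate | COC(=O)CCC(=O)Cl | starting material
8 | methyl 4-[(4S)-4-benzyl-2-thioxo-1,3-thiazolidin-3-yl]-4-oxobutanoate | COC(=O)CCC(=O)N1[C@@H](Cc2ccccc2)CSC1=S | intermediate
9 | trichlorotitanium (Z)-enolate of 8 | COC(=O)C/C=C(\O[Ti](Cl)(Cl)Cl)N1[C@@H](Cc2ccccc2)CSC1=S | intermediate
10 | trichlorotitanium syn-aldolate | COC(=O)C[C@H](C(=O)N1[C@@H](Cc2ccccc2)CSC1=S)[C@H](O[Ti](Cl)(Cl)Cl)/C=C(\I)CO[Si](c1ccccc1)(c1ccccc1)C(C)(C)C | intermediate
11 | trans-lactone imide (H-6β, H-7α) | O=C1C[C@H](C(=O)N2[C@@H](Cc3ccccc3)CSC2=S)[C@@H](/C=C(\I)CO[Si](c2ccccc2)(c3ccccc3)C(C)(C)C)O1 | intermediate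
12 | trans-lactone aldehyde (H-6β, H-7α) | O=C1C[C@H](C=O)[C@@H](/C=C(\I)CO[Si](c2ccccc2)(c3ccccc3)C(C)(C)C)O1 | intermediate
13 | acetone | CC(C)=O | starting material
14 | 8β-hydroxy ketone (C8 R) | O=C1C[C@H]([C@H](O)CC(C)=O)[C@@H](/C=C(\I)CO[Si](c2ccccc2)(c3ccccc3)C(C)(C)C)O1 | intermediate
15 | 8β-triethylsilyl ether of 14 | O=C1C[C@H]([C@H](O[Si](CC)(CC)CC)CC(C)=O)[C@@H](/C=C(\I)CO[Si](c2ccccc2)(c3ccccc3)C(C)(C)C)O1 | intermediate
16 | prop-2-yn-1-ol | C#CCO | starting material
17 | lithium cyclic alkenylaluminate from 16 | [Li+].[AlH2-]1OCC=C1 | intermediate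
18 | (Z)-3-(tributylstannyl)prop-2-en-1-ol | OC/C=C\[Sn](CCCC)(CCCC)CCCC | intermediate
19 | seco dienol (2Z,4E; C1-OH) | O=C1C[C@H]([C@H](O[Si](CC)(CC)CC)CC(C)=O)[C@@H](/C=C(CO[Si](c2ccccc2)(c3ccccc3)C(C)(C)C)\C=C/CO)O1 | intermediate
20 | seco C1 allylic bromide | O=C1C[C@H]([C@H](O[Si](CC)(CC)CC)CC(C)=O)[C@@H](/C=C(CO[Si](c2ccccc2)(c3ccccc3)C(C)(C)C)\C=C/CBr)O1 | intermediate
21 | seco C1 tetrahydrothiophenium tetrafluoroborate | O=C1C[C@H]([C@H](O[Si](CC)(CC)CC)CC(C)=O)[C@@H](/C=C(CO[Si](c2ccccc2)(c3ccccc3)C(C)(C)C)\C=C/C[S+]2CCCC2)O1.F[B-](F)(F)F | intermediate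
22 | dienylic sulfonium ylide | O=C1C[C@H]([C@H](O[Si](CC)(CC)CC)CC(C)=O)[C@@H](/C=C(CO[Si](c2ccccc2)(c3ccccc3)C(C)(C)C)\C=C/[CH-][S+]2CCCC2)O1 | intermediate
23 | anti betaine (ring A closed; C10 alkoxide, C1 sulfonium) | C1C(=O)O[C@@H]2/C=C(CO[Si](c4ccccc4)(c5ccccc5)C(C)(C)C)\C=C/[C@H]([S+]3CCCC3)[C@@]([O-])(C)C[C@@H](O[Si](CC)(CC)CC)[C@@H]12 | intermediate
24 | 1β,10α-epoxy-8β-(triethylsilyloxy)-15-(tert-butyldiphenylsilyloxy)-13-norgermacra-2Z,4E-dien-6α,12-olide | C1C(=O)O[C@@H]2/C=C(CO[Si](c4ccccc4)(c5ccccc5)C(C)(C)C)\C=C/[C@H]3O[C@]3(C)C[C@@H](O[Si](CC)(CC)CC)[C@@H]12 | intermediate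
25 | lithium enolate of 24 | C1=C([O-])O[C@@H]2/C=C(CO[Si](c4ccccc4)(c5ccccc5)C(C)(C)C)\C=C/[C@H]3O[C@]3(C)C[C@@H](O[Si](CC)(CC)CC)[C@@H]12.[Li+] | intermediate
26 | C11 dimethylaminomethyl lactone (CH2NMe2 anti to C8) | CN(C)C[C@@H]1C(=O)O[C@@H]2/C=C(CO[Si](c4ccccc4)(c5ccccc5)C(C)(C)C)\C=C/[C@H]3O[C@]3(C)C[C@@H](O[Si](CC)(CC)CC)[C@@H]12 | intermediate
27 | methiodide of 26 | C[N+](C)(C)C[C@@H]1C(=O)O[C@@H]2/C=C(CO[Si](c4ccccc4)(c5ccccc5)C(C)(C)C)\C=C/[C@H]3O[C@]3(C)C[C@@H](O[Si](CC)(CC)CC)[C@@H]12.[I-] | intermediate
28 | 1β,10α-epoxy-8β-(triethylsilyloxy)-15-(tert-butyldiphenylsilyloxy)germacra-2Z,4E,11(13)-trien-6α,12-olide | C=C1C(=O)O[C@@H]2/C=C(CO[Si](c4ccccc4)(c5ccccc5)C(C)(C)C)\C=C/[C@H]3O[C@]3(C)C[C@@H](O[Si](CC)(CC)CC)[C@@H]12 | intermediate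
29 | 8β-alcohol of 28 | C=C1C(=O)O[C@@H]2/C=C(CO[Si](c4ccccc4)(c5ccccc5)C(C)(C)C)\C=C/[C@H]3O[C@]3(C)C[C@@H](O)[C@@H]12 | intermediate
30 | but-2-yn-1-ol | CC#CCO | starting material
31 | sodium cyclic alkenylaluminate from 30 | [Na+].COCCO[Al-]1(OCCOC)OCC=C1C | intermediate
32 | (Z)-3-iodobut-2-en-1-ol | OC/C=C(\I)C | intermediate
33 | (Z)-3-iodobut-2-en-1-yl acetate | CC(=O)OC/C=C(\I)C | intermediate
34 | (Z)-4-acetoxy-2-methylbut-2-enoic acid | CC(=O)OC/C=C(\C(=O)O)C | intermediate
35 | mixed anhydride of 34 and 2,4,6-trichlorobenzoic acid | CC(=O)OC/C=C(\C(=O)OC(=O)c1c(Cl)cc(Cl)cc1Cl)C | intermediate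
36 | 15-O-tert-butyldiphenylsilyl ether of the target | C=C1C(=O)O[C@@H]2/C=C(CO[Si](c4ccccc4)(c5ccccc5)C(C)(C)C)\C=C/[C@H]3O[C@]3(C)C[C@@H](OC(=O)/C(C)=C\COC(C)=O)[C@@H]12 | intermediate
37 | CNP0103272.1 | C=C1C(=O)O[C@@H]2/C=C(CO)\C=C/[C@H]3O[C@]3(C)C[C@@H](OC(=O)/C(C)=C\COC(C)=O)[C@@H]12 | target

**Step count**
Total step count: 20.
Longest linear sequence: 15 steps (1–3, 5–8, 10–15, 19, 20).

**Steps most likely to fail**

1. **Step 13.**
   - What may go wrong: oligomerisation may outrun the medium-ring closure. Proton transfer from C9 to the ylide may be followed by loss of silanolate. Facial selectivity at C10 may be poor, or the C2=C3 geometry may drift in the ylide.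
   - Fallback (known chemistry; sets out from 19, returns at 24): dienol 19 is oxidised with MnO2 to the (2Z,4E)-dienal keto lactone F1. The keto aldehyde is closed by a titanium-induced pinacol macrocyclisation to the 1α,10α-diol F2 (TiCl3(DME)1.5, Zn–Cu couple, DME, high dilution, ambient temperature so that deoxygenation to the alkene does not set in). Selective mesylation of the secondary allylic hydroxyl group (MsCl, Et3N, −20 °C) gives the C1 mesylate F3. On addition of DBU the C10 alkoxide displaces the mesylate with inversion at C1, which gives 24.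

2. **Step 7.**
   - What may go wrong: enamine or enol formation at the aldehyde may lead to β-elimination of the lactone carboxylate from C6. The new C8 hydroxyl group may cause translactonisation. The catalyst preference may be mismatched with the substrate bias.

3. **Step 14.**
   - What may go wrong: the amide base may deprotonate next to the oxirane and isomerise it to an allylic alcohol, or aminomethylation of the hindered macrocyclic enolate may be incomplete.
   - Fallback (sets out from 24, returns at 28): Claisen condensation with diethyl oxalate (NaH, cat. EtOH, THF) gives the α-ethoxalyl lactone F4. Treatment with aqueous formaldehyde and K2CO3 then triggers aldol addition, acyl transfer to the new alkoxide and elimination of the oxalate half ester, which gives 28 without any strong amide base.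

**Further compounds**
F1 | step 13 | (2Z,4E)-dienal keto lactone (C1 aldehyde) | O=C1C[C@H]([C@H](O[Si](CC)(CC)CC)CC(C)=O)[C@@H](/C=C(CO[Si](c2ccccc2)(c3ccccc3)C(C)(C)C)\C=C/C=O)O1
F2 | step 13 | 1α,10α-dihydroxy-8β-(triethylsilyloxy)-15-(tert-butyldiphenylsilyloxy)-13-norgermacra-2Z,4E-dien-6α,12-olide | C1C(=O)O[C@@H]2/C=C(CO[Si](c4ccccc4)(c5ccccc5)C(C)(C)C)\C=C/[C@H](O)[C@@](O)(C)C[C@@H](O[Si](CC)(CC)CC)[C@@H]12
F3 | step 13 | C1 mesylate of F2 | C1C(=O)O[C@@H]2/C=C(CO[Si](c4ccccc4)(c5ccccc5)C(C)(C)C)\C=C/[C@H](OS(C)(=O)=O)[C@@](O)(C)C[C@@H](O[Si](CC)(CC)CC)[C@@H]12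
F4 | step 14 | α-ethoxalyl lactone from 24 (C11 configurationally labile) | CCOC(=O)C(=O)C1C(=O)O[C@@H]2/C=C(CO[Si](c4ccccc4)(c5ccccc5)C(C)(C)C)\C=C/[C@H]3O[C@]3(C)C[C@@H](O[Si](CC)(CC)CC)[C@@H]12
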